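## Structural features

The target is a eudesmane: a decalin in which ring A (C1–C5, C10) and ring B (C5–C10) share the C5–C10 bond, and the C10 methyl group and the C5 hydrogen lie on the same (β) face, so the fusion is cis. It has five stereocentres. C3 (α-angeloyloxy), C4 (α-acetoxy, β-methyl) and C5 are contiguous and lean on the quaternary C10. C7 (β-isopropyl) stands alone, next to the C8 ketone. In eudesmane numbering the configuration is 3R,4S,5S,7R,10R. The fragile groups are the angelate (Z, prone to isomerise to the E tiglate when activated), the tertiary acetate (liable to ionise or to shift to O3) and the enolisable C7 centre. C7 is, however, the stable epimer, because its isopropyl group is equatorial in the only chair pair that avoids a syn-diaxial contact of the C4 and C10 methyl groups. The real difficulty is the tertiary oxygen on C4. It sits on the concave α face of a cis-decalin, where an external oxidant would not be expected to attack. It is cis to O3, flanked by the ring-fusion carbon, and must carry a different acyl group from its neighbour. The feature used is the unit C3(O)–C4(CH3)(O)–C5 of ring A. With C3 at the ketone level it is a 2-hydroxy-2-methylcyclohexanone, the product of an acyloin ring enlargement of a 1-acetylcyclopentanol built on ring carbons C3, C2, C1, C10 and C5 of a cis-hydrindane. In that shift the C4 oxygen is the former acetyl oxygen and is delivered from inside the molecule.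

## Logic of the disconnections

21 to 19 and 20. The acetyl C–O4 bond is cut first, because the tertiary ester is the most labile group and should be made last. This leaves a hydroxy angelate with every stereocentre in place. The forward step must acylate a hindered axial tertiary hydroxyl without base, so that the ester on O3 neither migrates nor isomerises.

19 to 16 and 17 (through 18). The angeloyl C–O3 bond is cut. The secondary equatorial hydroxyl of 16 is far more reactive than the tertiary one, so no protecting group is needed. The forward step must transfer the Z acyl group without a nucleophilic catalyst.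

16 to 14 (through 15). The C3–H bond is removed and the C8 carbonyl is returned to its dioxolane. This gives an α-ketol with only one free ketone. The forward step needs hydride delivery to the β face of C3 and a ketal hydrolysis placed where only a diol is present.

14 to 13. The C4–C5 bond is cut and C5 is reconnected to C3. Ring A contracts to a cyclopentane that carries an acetyl and a hydroxyl group on C3, and the C4 stereocentre disappears. The forward shift must move C5 and not C2, and must run through the chelated rotamer with the two oxygens syn.

13 to 9 and 11 (through 12; 11 from 10). The C3–C4 bond is cut, which removes a two-carbon acyl-anion equivalent and leaves a plain cis-hydrindanone. The forward addition must come from the convex β face.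

9 to 6 and 7 (through 8). C2 is excised by cutting C2–C3 and C1–C2 and joining C1 to C3. This gives a cyclobutanone, which a ketene cycloaddition can make. The forward homologation must let the C1 methylene migrate and not the C5 methine.

6 to 5. Two C–H bonds on C1 are exchanged for C–Cl. The chlorines are what make the ketene reactive enough toward an unactivated alkene.

5 to 2 and 4 (4 from 3). The C3–C5 and C1–C10 bonds are cut in a [2+2] sense. Both ring-fusion centres and the quaternary C10 go back to a flat trisubstituted alkene. The forward step must be regioselective (carbonyl carbon to C5) and must add anti to the pseudoaxial ketal oxygen, that is, to the α face.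

2 to 1. The dioxolane is opened to the ketone and the double bond is returned to conjugation. The starting material is a chiral-pool enone that supplies C7. The forward ketalisation must shift the alkene to C5=C10 without enolising C7.

## Other disconnections considered

Alternative 1: The cut is the C1–C10 bond of ring A, with the C3–C8 bond restored in the retrosynthetic sense. The forward key step is an anionic oxy-Cope shift. KH with 18-crown-6 deprotonates the endo-vinyl bicyclo[2.2.2]octenol A1, and the [3,3] shift gives the enolate of the cis-fused enone A2, which has the MOM-protected C4 oxygen in place. A1 would come from a Diels–Alder reaction of a 6-oxygenated 4,6-dimethylcyclohexadienone, followed by vinyl-metal addition.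
- In its favour: the shift is concerted and must pass through a boat, so the cis fusion and the quaternary C10 follow from the geometry of A1. On this point it is better than the chosen plan, which relies on face selection in a cycloaddition and on the choice of migrating group. It is the equal of the chosen plan in placing the C4 oxygen on the α face, here because that oxygen is present before ring A exists.
- Against it: the alkene that must bring C6, C7 and the isopropyl group is unactivated, so a surrogate and later adjustment would be needed. The dienone is racemic and dimerises easily, so a single enantiomer needs an enantioselective cycloaddition or a resolution. After the shift, the C8=C9 alkene of A2 must still be oxidised regioselectively to the C8 ketone, and the MOM group exchanged for acetate next to an angelate.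
- Step economy: it is estimated to need about as many steps to A1 as the chosen route needs to 13, and more steps after the key step.

Alternative 2: The cut is C5–C6 of ring B. In the forward step Et2Zn opens the cyclopropanol of A3 to a zinc homoenolate. With catalytic CuBr·SMe2 and Me3SiCl this adds in a 6-exo conjugate addition to C5 of the enone, closing ring B and giving the silyl enol ether A4.
- In its favour: one mild, copper-catalysed step delivers the C8 ketone at its final position and a regiodefined C3=C4 enol silane. In functional-group placement this is better than the chosen key step. The cis fusion follows from the short tether and is the equal of the chosen plan's cycloaddition control.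
- Against it: A4 carries neither the isopropyl group nor the C4 oxygen. The isopropyl group would have to be added at C7 by enolate chemistry over several steps. The C4 oxygen would have to come from an external oxidant acting on the enol silane, which should prefer the convex β face, opposite to the α-oxygen required. The absolute configuration rests on the quaternary centre of A3, for which no chiral-pool source is at hand.
- Step economy: it is mechanistically sound but structurally incomplete, and poorer in step economy.

Alternative 3: The cut removes C8 (the bonds C7–C8 and C8–C9). In the forward step Me3SiCHN2 with BF3·OEt2 enlarges the cis-hydrindanone A5 to the decalinone A6. A5 would come from a proline-catalysed Hajos–Parrish annulation and a cis-selective hydrogenation.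
- In its favour: the absolute configuration comes from a catalytic asymmetric annulation and not from an epimerisable terpene ketone. The regiochemistry of the ring expansion is unambiguous, because one neighbour of the carbonyl is quaternary. On both points it is better than the chosen plan, whose step 4 uses the same reaction type with a less clear-cut choice.
- Against it: the carbonyl of A6 is at C9, not C8. A 1,2-carbonyl transposition and then introduction of the isopropyl group at C7 would be needed. The C4 hydroxyl would again have to be added from outside to the wrong (β) face, after the C4 configuration of A6 is erased.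
- Step economy: the key step forms ring B but leaves most of the oxidation pattern unsolved, so it is clearly poorer.

Key step: step 6

Assumption: (R)-piperitone of high enantiomeric purity is used; commercial material is checked and enriched before use if necessary, since C7 carries all absolute stereochemical information.
Convention: eudesmane locants are used for every intermediate, and β is the face of the C10 methyl group.
Remark: C5 is a ring-fusion methine and migrates as a secondary alkyl group. The aluminium reagent chosen is the tert-butoxide, which has no carbinol hydrogen and so cannot reduce the new ketone.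

Step 1
Reactants: 1 (R)-piperitone
Product: 2 (10R)-7-methyl-10-isopropyl-1,4-dioxaspiro[4.5]dec-7-ene
Conditions: HOCH2CH2OH, HC(OEt)3, p-TsOH·H2O (cat.), CH2Cl2, rt
Reagents that add atoms: ethylene glycol, OCCO
Why: Deconjugative ketalisation: the acid-catalysed reaction of a β-methyl enone runs through the linear dienol ether, which takes its proton back at C9, so the ketal should form with the double bond moved to C5=C10 (as with steroidal 4-en-3-ones); the orthoformate removes water at room temperature and keeps acid contact short, so that C7 is not enolised and stays R.

Step 2
Reactants: 2 (10R)-7-methyl-10-isopropyl-1,4-dioxaspiro[4.5]dec-7-ene; 3 trichloroacetyl chloride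
Product: 5 cis-fused dichlorocyclobutanone (8,8-dichloro-1-methyl-4-isopropylbicyclo[4.2.0]octane-3,7-dione 3-ethylene ketal; C=O on C5 and CCl2 on C10; C10 methyl with C5 hydrogen and isopropyl all β), via dichloroketene 4 (not isolated)
Conditions: Cl3CCOCl, Zn–Cu couple, Et2O–DME, 0 °C → rt, slow addition
Reagents that add atoms: trichloroacetyl chloride (3), ClC(Cl)(Cl)C(=O)Cl
Why: Ketene–alkene [2+2] cycloaddition (Staudinger-type): the less substituted, nucleophilic C5 bonds to the ketene carbonyl carbon and C10 to CCl2, and suprafacial addition across the alkene makes C5–H and C10–CH3 cis; in the half-chair with equatorial isopropyl the pseudoaxial dioxolane oxygen on C8 covers the β face, so the ketene should add to the α face, which puts hydrogen, methyl and isopropyl all β; DME ties up ZnCl2 and so protects the ketal.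

Step 3
Reactants: 5 cis-fused dichlorocyclobutanone
Product: 6 cis-fused cyclobutanone (1-methyl-4-isopropylbicyclo[4.2.0]octane-3,7-dione 3-ethylene ketal; configuration as in 5)
Conditions: Zn dust, NH4Cl, MeOH, rt
Reagents that add atoms: none
Why: Zinc-mediated reductive dechlorination of an α,α-dichlorocyclobutanone through its zinc enolate; the buffered neutral medium leaves the dioxolane alone, and the cis fusion is the only one a bicyclo[4.2.0]octanone tolerates.

Step 4
Reactants: 6 cis-fused cyclobutanone; 7 (trimethylsilyl)diazomethane
Product: 9 cis-hydrindanone (3a-methyl-6-isopropyl-cis-hexahydroindane-1,5-dione 5-ethylene ketal; eudesmane locants 3-oxo 10β-methyl 5β-H 7β-isopropyl 8-dioxolane), via 2-trimethylsilyl hydrindanone 8 (not isolated)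
Conditions: Me3SiCHN2, Sc(OSO2CF3)3 (10 mol %), CH2Cl2, −78 → 0 °C; then K2CO3 (cat.), MeOH, rt
Reagents that add atoms: (trimethylsilyl)diazomethane (7), C[Si](C)(C)C=[N+]=[N-]
Why: Lewis-acid-catalysed diazoalkane homologation (Tiffeneau–Demjanov-type 1,2-shift with loss of N2), driven by relief of cyclobutanone strain; the bulky silyl group should make the less substituted C1 methylene migrate in preference to the C5 methine, so the new carbon enters as C2 between C3 and C1, and mild methanolysis removes silicon; C5 and C10 are untouched and the catalytic scandium salt at low temperature spares the dioxolane.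

Step 5
Reactants: 9 cis-hydrindanone; 10 ethyl vinyl ether
Product: 13 3β-acetyl-3α-hydroxy cis-hydrindane 8-dioxolane (1-acetyl-3a-methyl-6-isopropyl-cis-hexahydroindan-1-ol-5-one ethylene ketal), via 1-ethoxyvinyllithium 11 (not isolated), via 1-ethoxyvinyl carbinol 12 (not isolated)
Conditions: CH2=CHOEt, t-BuLi, THF, −78 → 0 °C; then 9, −78 °C; then 0.5 M aq. HCl, THF, 0 °C
Reagents that add atoms: ethyl vinyl ether (10), C=COCC; water, O
Why: Addition of an acyl-anion equivalent (α-lithiated enol ether) to the ketone from the convex β face of the cis-hydrindane, since the α face is covered by ring B and its axial hydrogens; this sets C3 with the carbon substituent β and the hydroxyl α, and cold dilute acid then hydrolyses the enol ether much faster than the hindered dioxolane.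

Step 6
Reactants: 13 3β-acetyl-3α-hydroxy cis-hydrindane 8-dioxolane
Product: 14 4α-hydroxy-5βH-eudesmane-3,8-dione 8-ethylene ketal
Conditions: Al(O-t-Bu)3 (2 equiv), toluene, 100 °C; aq. KNaC4H4O6 work-up
Reagents that add atoms: none
Why: α-Ketol (acyloin) rearrangement: alkoxide exchange puts aluminium on O3 and the metal also binds the acetyl oxygen, so the two oxygens are held syn in a five-membered chelate while C4 is activated as the electrophile. The C3–C5 bond, which stands nearly perpendicular to the acetyl plane in this chelate, shifts with retention at C5 from C3 to C4 while C3–O becomes the carbonyl; the closest known case is the Lewis-acid D-homoannulation of 17-hydroxy-20-keto steroids. Ring A is closed by a 1,2-shift, that is, a one-carbon enlargement of the ring C3–C2–C1–C10–C5 by insertion of C4 between C3 and C5, and not by an end-to-end cyclisation, so the cis ring fusion is carried over unchanged. The one new stereocentre, C4, is fixed by the chelate: C5 adds to the acetyl face turned towards it, the former acetyl oxygen stays α beside O3 and the methyl group ends β. Two selectivities are needed: migration of C5 rather than C2, and reaction through the syn rotamer rather than the anti one. The first should follow from the higher migratory aptitude of the more substituted carbon under electron-deficient (Lewis-acid) conditions and from the rotamer that aligns C3–C5, in which the acetyl methyl eclipses the small C2 methylene and not the branched C5; the second follows from chelation. Relief of cyclopentane strain should pull the equilibrium to 14. The tert-butoxide ligands carry no transferable hydride, so the new C3 ketone is not reduced, and the dioxolane is inert to the aluminium alkoxide.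

Step 7
Reactants: 14 4α-hydroxy-5βH-eudesmane-3,8-dione 8-ethylene ketal
Product: 16 3α,4α-dihydroxy-5βH-eudesman-8-one, via diol ketal 15 (not isolated)
Conditions: NaBH4, MeOH, −20 → 0 °C; then 2 M aq. HCl, THF, rt
Reagents that add atoms: water, O
Why: Borohydride reduction by axial attack: the small hydride should approach C3 along the axial β trajectory, flanked only by axial hydrogens and anti to the axial C4–O bond, giving the equatorial 3α-alcohol cis to the 4α-hydroxyl (also the thermodynamically preferred epimer); aqueous acid in the same flask then hydrolyses the dioxolane while only a robust diol is present, and C7 keeps its equatorial β-isopropyl group, the stable configuration.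

Step 8
Reactants: 16 3α,4α-dihydroxy-5βH-eudesman-8-one; 17 angelic acid
Product: 19 3α-angeloyloxy-4α-hydroxy-5βH-eudesman-8-one, via angelic 2,4,6-trichlorobenzoic anhydride 18 (not isolated)
Conditions: 17, 2,4,6-Cl3C6H2COCl, Et3N, toluene, rt; then 16, 75 °C
Reagents that add atoms: angelic acid (17), C/C=C(/C)C(=O)O
Why: Yamaguchi-type mixed-anhydride esterification: the alcohol attacks the unhindered angeloyl carbonyl of 18, no nucleophilic catalyst is present so the Z double bond should not isomerise to the tiglate, and the equatorial secondary 3α-hydroxyl reacts while the axial tertiary 4α-hydroxyl does not.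

Step 9
Reactants: 19 3α-angeloyloxy-4α-hydroxy-5βH-eudesman-8-one; 20 acetic anhydride
Product: 21 4α-acetoxy-3α-angeloyloxy-5βH-eudesman-8-one (target CNP0322180.1; 3R,4S,5S,7R,10R)
Conditions: Ac2O, Sc(OSO2CF3)3 (5 mol %), MeCN, −20 → 0 °C
Reagents that add atoms: acetic anhydride (20), CC(=O)OC(C)=O
Why: Lewis-acid-catalysed acylation with an anhydride, the usual way to esterify hindered tertiary alcohols at low temperature, where ionisation at C4 and enol acetylation of the C8 ketone are slow; no base is present, so the angelate on O3 should neither migrate nor isomerise.

## Compound list

1 | (R)-piperitone, (6R)-6-isopropyl-3-methylcyclohex-2-en-1-one | CC1=CC(=O)[C@@H](C(C)C)CC1 | starting material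
2 | (10R)-7-methyl-10-isopropyl-1,4-dioxaspiro[4.5]dec-7-ene | CC1=CC[C@H](C(C)C)C2(OCCO2)C1 | intermediate
3 | trichloroacetyl chloride | ClC(Cl)(Cl)C(=O)Cl | starting material
4 | dichloroketene | ClC(Cl)=C=O | intermediate
5 | cis-fused dichlorocyclobutanone, 8,8-dichloro-1-methyl-4-isopropylbicyclo[4.2.0]octane-3,7-dione 3-ethylene ketal (methyl, ring-fusion H and isopropyl all β) | O=C1C(Cl)(Cl)[C@]2(C)CC3(OCCO3)[C@@H](C(C)C)C[C@H]12 | intermediate
6 | cis-fused cyclobutanone, 1-methyl-4-isopropylbicyclo[4.2.0]octane-3,7-dione 3-ethylene ketal | O=C1C[C@]2(C)CC3(OCCO3)[C@@H](C(C)C)C[C@H]12 | intermediate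
7 | (trimethylsilyl)diazomethane | C[Si](C)(C)C=[N+]=[N-] | starting material
8 | 2-trimethylsilyl derivative of 9 (C2 epimers) | O=C1C([Si](C)(C)C)C[C@]2(C)CC3(OCCO3)[C@@H](C(C)C)C[C@H]12 | intermediate
9 | cis-hydrindanone, 3a-methyl-6-isopropyl-cis-hexahydroindane-1,5-dione 5-ethylene ketal (10β-methyl, 5β-H, 7β-isopropyl) | O=C1CC[C@]2(C)CC3(OCCO3)[C@@H](C(C)C)C[C@H]12 | intermediate
10 | ethyl vinyl ether | C=COCC | starting material
11 | 1-ethoxyvinyllithium | [Li]C(=C)OCC | intermediate
12 | 3β-(1-ethoxyvinyl)-3α-hydroxy cis-hydrindane 8-dioxolane | C=C(OCC)[C@@]1(O)CC[C@]2(C)CC3(OCCO3)[C@@H](C(C)C)C[C@H]12 | intermediate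
13 | 3β-acetyl-3α-hydroxy cis-hydrindane 8-dioxolane | CC(=O)[C@@]1(O)CC[C@]2(C)CC3(OCCO3)[C@@H](C(C)C)C[C@H]12 | intermediate
14 | 4α-hydroxy-5βH-eudesmane-3,8-dione 8-ethylene ketal | O=C1CC[C@]2(C)CC3(OCCO3)[C@@H](C(C)C)C[C@@H]2[C@]1(C)O | intermediate
15 | 3α,4α-dihydroxy-5βH-eudesman-8-one ethylene ketal | O[C@@H]1CC[C@]2(C)CC3(OCCO3)[C@@H](C(C)C)C[C@@H]2[C@]1(C)O | intermediate
16 | 3α,4α-dihydroxy-5βH-eudesman-8-one | O[C@@H]1CC[C@]2(C)CC(=O)[C@@H](C(C)C)C[C@@H]2[C@]1(C)O | intermediate
17 | angelic acid, (Z)-2-methylbut-2-enoic acid | C/C=C(/C)C(=O)O | starting material
18 | angelic 2,4,6-trichlorobenzoic anhydride | C/C=C(/C)C(=O)OC(=O)c1c(Cl)cc(Cl)cc1Cl | intermediate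
19 | 3α-angeloyloxy-4α-hydroxy-5βH-eudesman-8-one | C/C=C(/C)C(=O)O[C@@H]1CC[C@]2(C)CC(=O)[C@@H](C(C)C)C[C@@H]2[C@]1(C)O | intermediate
20 | acetic anhydride | CC(=O)OC(C)=O | starting material
21 | 4α-acetoxy-3α-angeloyloxy-5βH-eudesman-8-one | C/C=C(/C)C(=O)O[C@@H]1CC[C@]2(C)CC(=O)[C@@H](C(C)C)C[C@@H]2[C@]1(C)OC(C)=O | target

Total step count: 9. Longest linear sequence: 9 steps, from 1 to 21.

## Least certain steps and fallbacks

**Step 6 (key step).** The most likely failure is competing migration of the C2 methylene in place of the C5 methine, or reaction through the unchelated anti rotamer. Both carbons flank C3, and the preference rests on migratory aptitude and a modest steric bias. Prolonged heating could also allow a further acyloin shift of the methyl group. The fallback sets out from 9 and comes back at 14, and it avoids any choice of migrating group at C4–C5.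
- A second scandium-catalysed Me3SiCHN2 homologation of 9 should insert a methylene between the carbonyl carbon and C2. This gives the cis-decalin-4-one ketal F1, in which the old carbonyl carbon is now C4 and keeps its bond to C5.
- Kinetic enolisation toward C3 (LiN(i-Pr)2, Me3SiCl) and Rubottom oxidation (m-CPBA) would give the 3-hydroxy-4-ketone F2; either C3 epimer serves.
- MeMgBr should add to C4 by equatorial attack from the open β face and give the 4β-methyl-4α-hydroxy diol F3.
- Parikh–Doering oxidation of the secondary C3 hydroxyl (SO3·pyridine, DMSO, Et3N) returns 14.

**Step 1.** The likely failures are partial loss of configurational integrity at C7 through acid-catalysed enolisation toward C7, and incomplete or exocyclic migration of the double bond. The fallback sets out from 1 and comes back at 2.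
- Soft enolisation with t-BuMe2SiOSO2CF3 and Et3N should remove a γ-hydrogen and leave the hindered C7–H alone, giving the linear silyl dienol ether F4.
- Ethylene glycol with catalytic pyridinium p-toluenesulfonate at 0 °C should protonate F4 at C9 and trap the oxocarbenium ion as 2, without an acidic ketone stage.

**Step 2.** The likely failures are addition to both faces of the alkene, since a single pseudoaxial oxygen gives limited shielding, and Lewis-acid damage to the β,γ-unsaturated ketal by ZnCl2. The fallback sets out from 2 and comes back at 6, so it also removes step 3.
- A keteniminium [2+2] cycloaddition (CH3CONMe2, (CF3SO2)2O, 2,4,6-collidine, ClCH2CH2Cl, reflux) forms the cyclobutaniminium triflate F5 with the same regiochemistry and no zinc salts.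
- The bulkier cationic partner should respond more strongly to the shielded β face.
- Aqueous NaHCO3 hydrolyses F5 directly to 6.

**Step 4.** The likely failures are competing migration of the C5 methine, which leads to the regioisomeric ketone, and repeated homologation. The fallback sets out from 6 and comes back at 9.
- Homologation with N2CHCO2Et and BF3·OEt2 at low temperature should favour migration of the less substituted carbon even more strongly. It stops at the enolisable β-keto ester F6, which resists a second insertion.
- Krapcho dealkoxycarbonylation (NaCl, wet DMSO, 150 °C) then gives 9.

**Step 5.** The likely failures are proton transfer from C2 to the basic vinyllithium in competition with addition, and partial loss of the dioxolane during the acidic unmasking. The fallback sets out from 9 and comes back at 13.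
- The less basic HC≡CMgBr should add from the same β face and give the 3β-ethynyl-3α-hydroxy compound F7.
- Markovnikov hydration with catalytic (Ph3P)AuN(SO2CF3)2 in wet 1,4-dioxane, under nearly neutral conditions, gives 13.

**Step 9.** The likely failures are incomplete acylation of the hindered axial tertiary hydroxyl, or ionisation at C4 with elimination under the Lewis acid. The fallback sets out from 16 and comes back at 21, and it reverses the order of the two acylations.
- MeC(OMe)3 with catalytic camphorsulfonic acid converts the cis-diol into the cyclic orthoacetate F8.
- Mild aqueous acetic acid should open F8 to the axial ester, the tertiary acetate with a free 3α-hydroxyl, F9.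
- F9 is then angeloylated under the conditions of step 8 to give 21.

## Further compounds

F1 | step 6 | 10β-methyl-7β-isopropyl-5βH-decalin-4,8-dione 8-ethylene ketal (15-nor-eudesmane-4,8-dione 8-dioxolane) | C1CC[C@]2(C)CC3(OCCO3)[C@@H](C(C)C)C[C@@H]2C1=O
F2 | step 6 | 3-hydroxy derivative of F1 (C3 epimers) | OC1CC[C@]2(C)CC3(OCCO3)[C@@H](C(C)C)C[C@@H]2C1=O
F3 | step 6 | 3,4α-dihydroxy-5βH-eudesman-8-one ethylene ketal (C3 epimers) | OC1CC[C@]2(C)CC3(OCCO3)[C@@H](C(C)C)C[C@@H]2[C@]1(C)O
F4 | step 1 | (6R)-1-(tert-butyldimethylsilyloxy)-6-isopropyl-3-methylcyclohexa-1,3-diene | CC1=CC[C@H](C(C)C)C(O[Si](C)(C)C(C)(C)C)=C1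
F5 | step 2 | N,N-dimethyliminium triflate of cyclobutanone 6 | C[N+](C)=C1C[C@]2(C)CC3(OCCO3)[C@@H](C(C)C)C[C@H]12.[O-]S(=O)(=O)C(F)(F)F
F6 | step 4 | ethyl 3-oxo cis-hydrindane-2-carboxylate 8-dioxolane (2-ethoxycarbonyl derivative of 9, C2 epimers) | O=C1C(C(=O)OCC)C[C@]2(C)CC3(OCCO3)[C@@H](C(C)C)C[C@H]12
F7 | step 5 | 3β-ethynyl-3α-hydroxy cis-hydrindane 8-dioxolane | C#C[C@@]1(O)CC[C@]2(C)CC3(OCCO3)[C@@H](C(C)C)C[C@H]12
F8 | step 9 | 3α,4α-O-(1-methoxyethylidene) derivative of 16 (cyclic orthoacetate) | COC1(C)O[C@@H]2CC[C@]3(C)CC(=O)[C@@H](C(C)C)C[C@@H]3[C@]2(C)O1
F9 | step 9 | 4α-acetoxy-3α-hydroxy-5βH-eudesman-8-one | O[C@@H]1CC[C@]2(C)CC(=O)[C@@H](C(C)C)C[C@@H]2[C@]1(C)OC(C)=O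
A1 | alternative 1 | 3-(methoxymethoxy)-3,5-dimethyl-7-isopropyl-2-vinylbicyclo[2.2.2]oct-5-en-2-ol (vinyl and isopropyl syn to the alkene bridge) | C=C[C@@]1(O)[C@H]2C=C(C)[C@H](C[C@@H]2C(C)C)[C@]1(C)OCOC
A2 | alternative 1 | cis-fused 4α-(methoxymethoxy)-5βH-eudesm-8-en-3-one | O=C1CC[C@]2(C)C=C[C@@H](C(C)C)C[C@@H]2[C@]1(C)OCOC
A3 | alternative 2 | 4-[(1-hydroxycyclopropyl)methyl]-2,4-dimethylcyclohex-2-en-1-one | CC1=C[C@@](C)(CC2(O)CC2)CCC1=O
A4 | alternative 2 | cis-fused 4,10-dimethyl-3-(trimethylsilyloxy)decal-3-en-8-one | C[Si](C)(C)OC1=C(C)[C@H]2CCC(=O)C[C@@]2(C)CC1
A5 | alternative 3 | cis-4,7a-dimethylhexahydroindane-1,5-dione 5-ethylene ketal | C12(OCCO1)CC[C@]3(C)C(=O)CC[C@@H]3[C@@H]2C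
A6 | alternative 3 | cis-4,10-dimethyldecalin-3,9-dione 3-ethylene ketal | C12(OCCO1)CC[C@]3(C)C(=O)CCC[C@@H]3[C@@H]2C
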